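## Retrosynthetic overview
1. Endgame: the C8 ester, the C14 aldehyde and the free side-chain alcohol are put in after ring closure, starting from an 8-O-MOM / 14-OH macrocycle.
2. C6–C7 cut: a 2-(bromomethyl)enoate becomes an allylchromium reagent, so the acrylate β-carbon C7 acts as donor toward the C6 enal. This closes the ten-membered carbocycle first, and O6 then closes on C12 to give the γ-lactone in the same operation.
3. C7=C11 comes from cross-metathesis with methyl 2-(bromomethyl)acrylate. The C14–OH and the ring-cis 1(10)-alkene come from SeO2 oxidation of the open chain.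
4. C8–C9 cut through the diol: metalated allyl MOM ether (an α-alkoxy carbanion equivalent on a chiral borane) adds to 8-oxogeranyl acetate. This sets C8 and C9 and tells the two oxygens apart.
5. Carbon sources: geranyl acetate gives C1–C6, C9, C10, C14 and C15. Allyl alcohol gives C7 and C8. Methyl 2-(bromomethyl)acrylate gives C11–C13.

Assumption: positions are numbered as in germacranolides (ring C1–C10, lactone C11–C13, C14 on C10, C15 on C4). With this numbering the target is 6R,7S,8S,9S, with a 4E alkene and with C2 and C9 cis on the 1(10)-alkene.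

## Route

Step 1
Reactants: 1 geranyl acetate
Product: 2 (2E,6E)-3,7-dimethyl-8-oxoocta-2,6-dien-1-yl acetate
Conditions: SeO2 (1.1 equiv), 1,4-dioxane, 80 °C
Reagents that add atoms: selenium dioxide, O=[Se]=O
Why: Riley allylic oxidation (ene reaction, then 2,3-sigmatropic shift) attacks only the electron-rich terminal alkene, not the one deactivated by the allylic acetate, and gives the E-enal whose formyl carbon becomes C9 and whose remaining methyl becomes C14.

Step 2
Reactants: 3 allyl alcohol; 4 dimethoxymethane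
Product: 5 3-(methoxymethoxy)prop-1-ene (allyl MOM ether)
Conditions: LiBr, p-TsOH·H2O (cat.), neat 4, rt
Reagents that add atoms: none
Why: Acid-catalysed transacetalisation driven by excess dimethoxymethane gives the MOM ether without chloromethyl methyl ether; no stereocenter is involved.

Step 3
Reactants: 5 allyl MOM ether; 2 8-oxogeranyl acetate
Product: 9 (2E,6E,8S,9S)-9-(methoxymethoxy)-3,7-dimethylundeca-2,6,10-triene-1,8-diol, via lithiated allyl ether 6 (not isolated), via allylborane 7 (not isolated), via borinate 8 (not isolated)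
Conditions: s-BuLi, THF, −78 °C; (+)-Ipc2BOMe; BF3·OEt2; 2, −78 °C; then 3 M NaOH, 30% H2O2, rt
Reagents that add atoms: none
Why: In this Brown alkoxyallylboration the metalated allyl ether is an α-alkoxy carbanion equivalent, so carbinol carbon C8 attacks formyl carbon C9 (both acceptors by nature) through a closed chair in which the Z-borane gives the 8,9-syn diol and the ligands from (−)-α-pinene select the face that gives 8S,9S, leaving O8 as MOM ether and O9 free, while the basic peroxide work-up also saponifies the primary acetate.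

Step 4
Reactants: 9 diol
Product: 10 (2E,6E,8S,9S)-8-hydroxy-9-(methoxymethoxy)-3,7-dimethylundeca-2,6,10-trienal
Conditions: TEMPO (10 mol %), PhI(OAc)2, CH2Cl2, rt
Reagents that add atoms: none
Why: The oxoammonium (TEMPO/PhI(OAc)2) oxidation takes the unhindered primary allylic alcohol and leaves the hindered secondary C9 carbinol, gives the E-enal at C6 without touching a stereocenter, and makes C4=C5 electron-poor for step 6.

Step 5
Reactants: 10 hydroxy enal
Product: 11 (3S,4S,5E,9E)-3-(methoxymethoxy)-5,9-dimethyl-11-oxoundeca-1,5,9-trien-4-yl acetate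
Conditions: Ac2O, pyridine, DMAP (cat.), CH2Cl2, 0 °C
Reagents that add atoms: acetic anhydride, CC(=O)OC(C)=O
Why: DMAP-catalysed acetylation of the only free hydroxyl group installs the C9 acetate of the target with retention at C9.

Step 6
Reactants: 11 acetate enal
Product: 12 (3S,4S,5Z,9E)-5-(hydroxymethyl)-3-(methoxymethoxy)-9-methyl-11-oxoundeca-1,5,9-trien-4-yl acetate
Conditions: SeO2 (0.3 equiv), t-BuOOH (3 equiv), salicylic acid (0.1 equiv), CH2Cl2, 0 °C to rt
Reagents that add atoms: selenium dioxide, O=[Se]=O; tert-butyl hydroperoxide, CC(C)(C)OO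
Why: In this catalytic Sharpless-type SeO2 allylic hydroxylation only C1=C10 is electron-rich enough to react (C4=C5 is an enal, C7 is a monosubstituted vinyl), the ene step takes a hydrogen from the C14 methyl, and the 2,3-sigmatropic shift rebuilds the alkene with CH2OH trans to the C2 chain, which turns the alkene into the arrangement with C2 cis to C9 that the target needs.

Step 7
Reactants: 12 allylic alcohol; 13 methyl 2-(bromomethyl)acrylate
Product: 14 methyl (2Z,4S,5S,6Z,10E)-5-acetoxy-2-(bromomethyl)-6-(hydroxymethyl)-4-(methoxymethoxy)-10-methyl-12-oxododeca-2,6,10-trienoate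
Conditions: 13 (5 equiv), second-generation Hoveyda–Grubbs catalyst (10 mol %), CH2Cl2, 40 °C
Reagents that add atoms: none
Why: In this olefin cross-metathesis the only terminal alkene of 12 exchanges its CH2 for the C11–C13 acrylate unit, the trisubstituted alkenes are inert, and the alkene geometry formed does not matter because it equilibrates in step 8.

Step 8
Reactants: 14 allylic bromide enal
Product: 17 (6R,7S,8S,9S)-9-acetoxy-14-hydroxy-8-(methoxymethoxy)germacra-1(10),4E,11(13)-trien-12,6-olide (C2 cis to C9), via allylchromium 15 (not isolated), via hydroxy ester 16 (not isolated)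
Conditions: CrCl2 (10 equiv), THF–DMF, rt, syringe-pump addition to 2 mM; aq. NH4Cl; then PPTS (cat.), CH2Cl2, rt
Reagents that add atoms: none
Why: In this intramolecular Nozaki–Hiyama (Barbier-type) 2-(alkoxycarbonyl)allylation, divalent chromium makes an allylchromium reagent in which C7, normally the electrophilic β-carbon of the acrylate, is the donor (homoenolate equivalent) that attacks the equally electrophilic formyl carbon C6 through a closed chair with C8 trans to CH2Cr and the C5 alkenyl group equatorial (6,7-anti, hence the trans-lactone once O6 closes on C12), while allylic 1,3-strain at C8 (C9 outward, O8 inward, H8 anti) exposes the face that gives 7S next to 8S, so ring, lactone, exocyclic methylene, C6 and C7 form in one operation.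

Step 9
Reactants: 17 macrocyclic allylic alcohol
Product: 18 (6R,7S,8S,9S)-9-acetoxy-8-(methoxymethoxy)-14-oxogermacra-1(10),4E,11(13)-trien-12,6-olide
Conditions: MnO2 (20 equiv), CH2Cl2, rt
Reagents that add atoms: none
Why: MnO2 oxidises the single primary allylic alcohol to the enal, whose CHO stays trans to C2 (the stable enal geometry), and touches no ester, alkene or stereocenter.

Step 10
Reactants: 18 MOM ether
Product: 20 (6R,7R,8S,9S)-9-acetoxy-8-hydroxy-14-oxogermacra-1(10),4E,11(13)-trien-12,6-olide, via bromomethyl ether 19 (not isolated)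
Conditions: Me2BBr (2.5 equiv), CH2Cl2, −78 °C; then sat. aq. NaHCO3–THF
Reagents that add atoms: none
Why: Bromoborane acetal cleavage at −78 °C breaks only the O–CH2–O unit and keeps the C8–O bond (retention at C8), and the C9 acetate does not ionise because its alkene is now an electron-poor enal.

Step 11
Reactants: 21 ethyl 2-(hydroxymethyl)acrylate
Product: 22 ethyl 2-[(tert-butyldimethylsilyloxy)methyl]acrylate
Conditions: TBSCl, imidazole, CH2Cl2, 0 °C to rt
Reagents that add atoms: tert-butyldimethylsilyl chloride, CC(C)(C)[Si](C)(C)Cl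
Why: Standard imidazole-mediated silylation masks the side-chain alcohol so that the acid cannot acylate itself.

Step 12
Reactants: 22 silyl ether ester
Product: 23 2-[(tert-butyldimethylsilyloxy)methyl]acrylic acid
Conditions: LiOH, THF–H2O, 0 °C; then 1 M HCl to pH 4
Reagents that add atoms: lithium hydroxide, [Li+].[OH-]
Why: Cold saponification cleaves the ethyl ester faster than hydroxide adds to the hindered acrylate, and the TBS ether survives base.

Step 13
Reactants: 23 protected side-chain acid; 20 C8 alcohol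
Product: 25 8-O-{2-[(tert-butyldimethylsilyloxy)methyl]acryloyl} derivative of 20 (6R,7S,8S,9S), via mixed anhydride 24 (not isolated)
Conditions: 2,4,6-trichlorobenzoyl chloride, Et3N, toluene, rt; then 20, DMAP, toluene, rt
Reagents that add atoms: none
Why: Yamaguchi esterification acylates the hindered 8β-hydroxyl at oxygen (retention at C8) under conditions mild enough for the enal, the acetate and the α-methylene lactone.

Step 14
Reactants: 25 silyl-protected target
Product: 26 target CNP0177123.1
Conditions: HF·pyridine, THF–pyridine, 0 °C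
Reagents that add atoms: none
Why: Buffered fluoride desilylation frees the primary alcohol without acyl migration, conjugate addition or epimerisation.

## Compound list
1 | geranyl acetate | CC(C)=CCC/C(C)=C/COC(C)=O | starting material
2 | (2E,6E)-3,7-dimethyl-8-oxoocta-2,6-dien-1-yl acetate | CC(=O)OC/C=C(\C)CC/C=C(\C)C=O | intermediate
3 | allyl alcohol | C=CCO | starting material
4 | dimethoxymethane | COCOC | starting material
5 | 3-(methoxymethoxy)prop-1-ene | C=CCOCOC | intermediate
6 | (Z)-3-(methoxymethoxy)allyllithium | COCO/C=C\C[Li] | intermediate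
7 | [(Z)-3-(methoxymethoxy)allyl]diisopinocampheylborane, ligands from (−)-α-pinene | COCO/C=C\CB([C@H]1C[C@H]2C[C@@H]([C@@H]1C)C2(C)C)[C@H]1C[C@H]2C[C@@H]([C@@H]1C)C2(C)C | intermediate
8 | diisopinocampheylborinate of the 8S,9S adduct, C6 acetate still in place | C=C[C@H](OCOC)[C@@H](OB([C@H]1C[C@H]2C[C@@H]([C@@H]1C)C2(C)C)[C@H]1C[C@H]2C[C@@H]([C@@H]1C)C2(C)C)/C(C)=C/CC/C(C)=C/COC(C)=O | intermediate
9 | (2E,6E,8S,9S)-9-(methoxymethoxy)-3,7-dimethylundeca-2,6,10-triene-1,8-diol | C=C[C@H](OCOC)[C@@H](O)/C(C)=C/CC/C(C)=C/CO | intermediate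
10 | (2E,6E,8S,9S)-8-hydroxy-9-(methoxymethoxy)-3,7-dimethylundeca-2,6,10-trienal | C=C[C@H](OCOC)[C@@H](O)/C(C)=C/CC/C(C)=C/C=O | intermediate
11 | (3S,4S,5E,9E)-3-(methoxymethoxy)-5,9-dimethyl-11-oxoundeca-1,5,9-trien-4-yl acetate | C=C[C@H](OCOC)[C@@H](OC(C)=O)/C(C)=C/CC/C(C)=C/C=O | intermediate
12 | (3S,4S,5Z,9E)-5-(hydroxymethyl)-3-(methoxymethoxy)-9-methyl-11-oxoundeca-1,5,9-trien-4-yl acetate | C=C[C@H](OCOC)[C@@H](OC(C)=O)/C(CO)=C\CC/C(C)=C/C=O | intermediate
13 | methyl 2-(bromomethyl)acrylate | C=C(CBr)C(=O)OC | starting material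
14 | methyl (2Z,4S,5S,6Z,10E)-5-acetoxy-2-(bromomethyl)-6-(hydroxymethyl)-4-(methoxymethoxy)-10-methyl-12-oxododeca-2,6,10-trienoate | COC(=O)/C(CBr)=C/[C@H](OCOC)[C@@H](OC(C)=O)/C(CO)=C\CC/C(C)=C/C=O | intermediate
15 | allylchromium dichloride from 14, C8 trans to CH2Cr | COC(=O)/C(C[Cr](Cl)Cl)=C\[C@H](OCOC)[C@@H](OC(C)=O)/C(CO)=C\CC/C(C)=C/C=O | intermediate
16 | ten-membered 6-hydroxy 12-methyl ester (6R,7S,8S,9S), drawn as the free alcohol | COCO[C@H]1[C@@H](C(=C)C(=O)OC)[C@H](O)/C=C(\C)CC/C=C(/CO)[C@@H]1OC(C)=O | intermediate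
17 | (6R,7S,8S,9S)-9-acetoxy-14-hydroxy-8-(methoxymethoxy)germacra-1(10),4E,11(13)-trien-12,6-olide, C2 cis to C9 | COCO[C@H]1[C@H]2C(=C)C(=O)O[C@@H]2/C=C(\C)CC/C=C(/CO)[C@@H]1OC(C)=O | intermediate
18 | 14-oxo analogue of 17 | COCO[C@H]1[C@H]2C(=C)C(=O)O[C@@H]2/C=C(\C)CC/C=C(/C=O)[C@@H]1OC(C)=O | intermediate
19 | 8-O-(bromomethyl) ether of 20 | BrCO[C@H]1[C@H]2C(=C)C(=O)O[C@@H]2/C=C(\C)CC/C=C(/C=O)[C@@H]1OC(C)=O | intermediate
20 | (6R,7R,8S,9S)-9-acetoxy-8-hydroxy-14-oxogermacra-1(10),4E,11(13)-trien-12,6-olide | O[C@H]1[C@H]2C(=C)C(=O)O[C@@H]2/C=C(\C)CC/C=C(/C=O)[C@@H]1OC(C)=O | intermediate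
21 | ethyl 2-(hydroxymethyl)acrylate | C=C(CO)C(=O)OCC | starting material
22 | ethyl 2-[(tert-butyldimethylsilyloxy)methyl]acrylate | C=C(CO[Si](C)(C)C(C)(C)C)C(=O)OCC | intermediate
23 | 2-[(tert-butyldimethylsilyloxy)methyl]acrylic acid | C=C(CO[Si](C)(C)C(C)(C)C)C(=O)O | intermediate
24 | mixed anhydride of 23 with 2,4,6-trichlorobenzoic acid | C=C(CO[Si](C)(C)C(C)(C)C)C(=O)OC(=O)c1c(Cl)cc(Cl)cc1Cl | intermediate
25 | O-TBS ether of the target | C=C(CO[Si](C)(C)C(C)(C)C)C(=O)O[C@H]1[C@H]2C(=C)C(=O)O[C@@H]2/C=C(\C)CC/C=C(/C=O)[C@@H]1OC(C)=O | intermediate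
26 | CNP0177123.1 | C=C(CO)C(=O)O[C@H]1[C@H]2C(=C)C(=O)O[C@@H]2/C=C(\C)CC/C=C(/C=O)[C@@H]1OC(C)=O | target

## Step count and risks
Total steps: 14. Longest linear sequence: 11 (steps 1, 3–10, 13 and 14).

**Step 8 (macrocyclisation).** The risks are oligomers, 1,4-elimination of the C8 oxygen from the allylchromium reagent, and the unusual Z,E chain with a free hydroxyl group.
- The fallback sets out from 11 and comes back at 17. It closes the ring before any oxidation at C14.
- Compound 11 is cross-metathesised with 13 to the C14-methyl all-E allylic bromide F6. This bromide has no free hydroxyl group and has the chain geometry of the known germacranolide closures.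
- CrCl2 closes it to the (1(10)E,4E)-germacranolide F7.
- SeO2/t-BuOOH on the ring then hydroxylates C14 through the same ene and 2,3-shift sequence. That sequence turns the 1(10)-alkene into the ring-cis form and gives 17.

**Step 7 (cross-metathesis).** The risk is the pairing of a hindered allylic ether with a 1,1-disubstituted acrylate.
- The fallback sets out from 10 and comes back at 18. It makes the metathesis ring-closing through a temporary ester at O9.
- Compound 10 is esterified with 2-(bromomethyl)acrylic acid (DCC, DMAP) to the O9 2-(bromomethyl)acrylate F1.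
- The second-generation Grubbs catalyst closes the six-membered bromomethyl dihydropyranone F2.
- SeO2/t-BuOOH gives the C14 alcohol F3.
- CrCl2 then cyclises through an allylchromium reagent locked with C8 trans to CH2Cr and attacked anti to the OMOM group. The O6 alkoxide takes over the acyl group (δ-lactone to γ-lactone) to give the 9,14-diol F4.
- MnO2 gives the 9-hydroxy enal F5, and Ac2O/pyridine gives 18.

**Step 6 (SeO2 on the open chain).** The risks are a slow ene step next to the acetate, over-oxidation, and loss of geometric control beside the bulky C9 group.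

## Further compounds
F1 | step 7 | O9 2-(bromomethyl)acrylate of 10, 8S,9S | C=C[C@H](OCOC)[C@@H](OC(=O)C(=C)CBr)/C(C)=C/CC/C(C)=C/C=O
F2 | step 7 | 3-(bromomethyl)-5-(methoxymethoxy)-6-alkenyl-5,6-dihydro-2H-pyran-2-one (O9–C12 lactone), 8S,9S | BrCC1=C[C@H](OCOC)[C@H](/C(C)=C/CC/C(C)=C/C=O)OC1=O
F3 | step 7 | C14-hydroxy derivative of F2, C2 cis to C9 | BrCC1=C[C@H](OCOC)[C@H](/C(CO)=C\CC/C(C)=C/C=O)OC1=O
F4 | step 7 | (6R,7S,8S,9S)-9,14-dihydroxy-8-(methoxymethoxy)germacra-1(10),4E,11(13)-trien-12,6-olide | COCO[C@H]1[C@H]2C(=C)C(=O)O[C@@H]2/C=C(\C)CC/C=C(/CO)[C@@H]1O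
F5 | step 7 | 9-hydroxy-14-oxo analogue of F4 | COCO[C@H]1[C@H]2C(=C)C(=O)O[C@@H]2/C=C(\C)CC/C=C(/C=O)[C@@H]1O
F6 | step 8 | C14-methyl all-E analogue of 14 | COC(=O)/C(CBr)=C/[C@H](OCOC)[C@@H](OC(C)=O)/C(C)=C/CC/C(C)=C/C=O
F7 | step 8 | (6R,7S,8S,9S)-9-acetoxy-8-(methoxymethoxy)germacra-1(10)E,4E,11(13)-trien-12,6-olide | COCO[C@H]1[C@H]2C(=C)C(=O)O[C@@H]2/C=C(\C)CC/C=C(\C)[C@@H]1OC(C)=O
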